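**Retrosynthetic overview**
- The target comes from the macrocyclic 8α-alcohol by O-methacrylation, outer-face epoxidation of the ring-trans C1=C10 alkene and desilylation of O15.
- Key disconnection C7–C8: C7, normally the electrophilic β-carbon of a butenolide, is made nucleophilic as the γ-terminus of an allylchromium (a homoenolate-type donor) and attacks the C8 aldehyde. This closes the ten-membered ring and sets C7 and C8 from C6.
- The butenolide comes from ring-closing metathesis of the 2-(bromomethyl)acrylate of an (S)-dienol, itself made by catalytic asymmetric vinylation of a Z-enal (sets C6).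
- The acyclic chain comes from a B-alkyl Suzuki coupling (C3–C4); both trisubstituted alkenes are set by anti-additions to alkynes (2-butyne-1,4-diol for C4=C5, propargyl alcohol for C1=C10).
- Ring order: butenolide (step 9), ten-membered carbocycle (step 11), oxirane (step 13).

Assumption: locants C1–C15 are germacrane locants (ring C1–C10, lactone carbons C11–C13, C14 on C10, C15 on C4); the target is the (1R,6R,7R,8S,10S) isomer; TBS = tert-butyldimethylsilyl.

**Step 1**
Reactants: 1 but-2-yne-1,4-diol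
Product: 2 4-[(tert-butyldimethylsilyl)oxy]but-2-yn-1-ol
Conditions: NaH (1.0 equiv), THF, 0 °C; then TBSCl (1.0 equiv), rt
Reagents that add atoms: tert-butyldimethylsilyl chloride, CC(C)(C)[Si](C)(C)Cl
Why: Monosilylation through the sparingly soluble monosodium alkoxide (Williamson-type O-silylation) caps the future O15 and leaves the C6 hydroxyl free to direct step 2; no stereocentre is involved.

**Step 2**
Reactants: 2 4-[(tert-butyldimethylsilyl)oxy]but-2-yn-1-ol
Product: 4 (2Z)-4-[(tert-butyldimethylsilyl)oxy]-3-iodobut-2-en-1-ol, via cyclic alkenylaluminate 3 (not isolated)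
Conditions: NaAlH2(OCH2CH2OMe)2 (1.5 equiv), THF, 0 °C; then I2, THF, −78 to 0 °C; aq. Rochelle salt
Reagents that add atoms: iodine, [I][I]
Why: Hydroxyl-directed trans-hydroalumination puts aluminium on the distal alkyne carbon inside a five-membered chelate, and iodinolysis with retention gives the vinyl iodide with C15 trans to C6, the geometry of the ring-cis C4=C5 alkene.

**Step 3**
Reactants: 5 prop-2-yn-1-ol, 6 (1,3-dioxolan-2-ylmethyl)magnesium bromide, 7 bromoethene
Product: 9 (2Z)-2-(1,3-dioxolan-2-ylmethyl)penta-2,4-dien-1-ol, via vinylmagnesium chelate 8 (not isolated)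
Conditions: 6 (2.5 equiv), CuI (10 mol%), THF, −10 °C to rt; then 7 (3 equiv), Pd(PPh3)4 (5 mol%), rt to 40 °C; aq. NH4Cl
Reagents that add atoms: none
Why: Copper-catalysed, alkoxide-directed anti-carbomagnesiation of the propargylic alcohol puts the C9–C8 acetal unit on C10 and leaves a vinylmagnesium cis to the CH2O group, and its Kumada–Corriu coupling with bromoethene (retention) fixes C2 cis to C14 and C9 trans to C2.

**Step 4**
Reactants: 9 (2Z)-2-(1,3-dioxolan-2-ylmethyl)penta-2,4-dien-1-ol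
Product: 10 (2Z)-2-(1,3-dioxolan-2-ylmethyl)penta-2,4-dien-1-yl acetate
Conditions: Ac2O, pyridine, DMAP (cat.), CH2Cl2, 0 °C to rt
Reagents that add atoms: acetic anhydride, CC(=O)OC(C)=O
Why: Simple O-acylation installs the C14 acetate of the target early, so the C14 and C6 hydroxyls never have to be distinguished.

**Step 5**
Reactants: 10 (2Z)-2-(1,3-dioxolan-2-ylmethyl)penta-2,4-dien-1-yl acetate, 4 (2Z)-4-[(tert-butyldimethylsilyl)oxy]-3-iodobut-2-en-1-ol
Product: 12 (2Z,6E)-6-{[(tert-butyldimethylsilyl)oxy]methyl}-2-(1,3-dioxolan-2-ylmethyl)-8-hydroxyocta-2,6-dien-1-yl acetate, via B-alkyl-9-BBN borane 11 (not isolated)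
Conditions: 10, 9-BBN, THF, 0 °C to rt; then 4, Pd(dppf)Cl2 (5 mol%), AsPh3 (10 mol%), aq. K3PO4, DMF, rt
Reagents that add atoms: none
Why: 9-BBN hydroborates only the terminal CH2 of the diene, and the B-alkyl Suzuki–Miyaura coupling with the vinyl iodide proceeds with retention at room temperature (C3 cis to C6), fast enough to outcompete ionisation of the allylic acetate by zerovalent palladium.

**Step 6**
Reactants: 12 (2Z,6E)-6-{[(tert-butyldimethylsilyl)oxy]methyl}-2-(1,3-dioxolan-2-ylmethyl)-8-hydroxyocta-2,6-dien-1-yl acetate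
Product: 13 (2Z,6E)-6-{[(tert-butyldimethylsilyl)oxy]methyl}-2-(1,3-dioxolan-2-ylmethyl)-8-oxoocta-2,6-dien-1-yl acetate
Conditions: MnO2 (20 equiv), CH2Cl2, rt
Reagents that add atoms: none
Why: Allylic oxidation with MnO2 touches only the allylic alcohol and preserves the geometry of β,β-disubstituted enals (as in nerol to neral).

**Step 7**
Reactants: 13 (2Z,6E)-6-{[(tert-butyldimethylsilyl)oxy]methyl}-2-(1,3-dioxolan-2-ylmethyl)-8-oxoocta-2,6-dien-1-yl acetate
Product: 14 (2Z,6E,8S)-6-{[(tert-butyldimethylsilyl)oxy]methyl}-2-(1,3-dioxolan-2-ylmethyl)-8-hydroxydeca-2,6,9-trien-1-yl acetate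
Conditions: CH2=CHMgBr (2.4 equiv) + ZnCl2 (1.2 equiv), THF then dioxane (magnesium salts filtered off); (2S)-(−)-3-exo-morpholinoisoborneol (10 mol%), toluene, −30 to 0 °C; aq. NH4Cl
Reagents that add atoms: vinylmagnesium bromide, C=C[Mg]Br
Why: Amino-alcohol-catalysed asymmetric 1,2-addition of divinylzinc to the aldehyde (the ligand directs Si-face attack) sets C6 as the S-carbinol, which becomes 6R in the lactone, and the organozinc leaves acetate and acetal untouched.

**Step 8**
Reactants: 14 (2Z,6E,8S)-6-{[(tert-butyldimethylsilyl)oxy]methyl}-2-(1,3-dioxolan-2-ylmethyl)-8-hydroxydeca-2,6,9-trien-1-yl acetate, 15 2-(bromomethyl)prop-2-enoic acid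
Product: 16 (2Z,6E,8S)-8-{[2-(bromomethyl)prop-2-enoyl]oxy}-6-{[(tert-butyldimethylsilyl)oxy]methyl}-2-(1,3-dioxolan-2-ylmethyl)deca-2,6,9-trien-1-yl acetate
Conditions: 15, DCC, DMAP (5 mol%), CH2Cl2, −10 to 0 °C
Reagents that add atoms: none
Why: Steglich esterification at low temperature acylates the only free hydroxyl without ionising the bis-allylic carbinol, so C6 is untouched.

**Step 9**
Reactants: 16 (2Z,6E,8S)-8-{[2-(bromomethyl)prop-2-enoyl]oxy}-6-{[(tert-butyldimethylsilyl)oxy]methyl}-2-(1,3-dioxolan-2-ylmethyl)deca-2,6,9-trien-1-yl acetate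
Product: 17 (2Z,6E)-7-[(2R)-4-(bromomethyl)-5-oxo-2,5-dihydrofuran-2-yl]-6-{[(tert-butyldimethylsilyl)oxy]methyl}-2-(1,3-dioxolan-2-ylmethyl)hepta-2,6-dien-1-yl acetate
Conditions: second-generation Hoveyda–Grubbs catalyst RuCl2(H2IMes)(=CH-C6H4-2-OiPr) (5 mol%), 1,4-benzoquinone (10 mol%), toluene (5 mM), 70 °C
Reagents that add atoms: none
Why: Ring-closing metathesis starts at the monosubstituted vinyl group and closes onto the 1,1-disubstituted acrylate to give the butenolide, while the trisubstituted chain alkenes are inert and C6 is retained.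

**Step 10**
Reactants: 17 (2Z,6E)-7-[(2R)-4-(bromomethyl)-5-oxo-2,5-dihydrofuran-2-yl]-6-{[(tert-butyldimethylsilyl)oxy]methyl}-2-(1,3-dioxolan-2-ylmethyl)hepta-2,6-dien-1-yl acetate
Product: 18 (2Z,6E)-7-[(2R)-4-(bromomethyl)-5-oxo-2,5-dihydrofuran-2-yl]-6-{[(tert-butyldimethylsilyl)oxy]methyl}-2-(2-oxoethyl)hepta-2,6-dien-1-yl acetate
Conditions: Er(OTf)3 (5 mol%), MeNO2 saturated with H2O, rt
Reagents that add atoms: water, O
Why: Mild lanthanide-triflate-catalysed acetal hydrolysis frees the C8 aldehyde without acid strong enough to cleave the silyl ether or move the β,γ-alkene into conjugation.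

**Step 11**
Reactants: 18 (2Z,6E)-7-[(2R)-4-(bromomethyl)-5-oxo-2,5-dihydrofuran-2-yl]-6-{[(tert-butyldimethylsilyl)oxy]methyl}-2-(2-oxoethyl)hepta-2,6-dien-1-yl acetate
Product: 20 (6R,7R,8S)-14-acetoxy-15-[(tert-butyldimethylsilyl)oxy]-8-hydroxygermacra-1(10),4,11(13)-trien-12,6-olide, via allylchromium species 19 (not isolated)
Conditions: CrCl2 (10 equiv), DMF, rt, syringe-pump addition of 18 (final 2 mM); pH 7 buffer work-up
Reagents that add atoms: none
Why: Proposed new method: two equivalents of divalent chromium turn the allylic bromide into a cyclic allylchromium in which C7, the normally electrophilic β-carbon of the butenolide, is the nucleophilic γ-terminus (a homoenolate-type donor) that adds to the electrophilic C8 aldehyde through a six-membered chair transition state with the aldehyde chain and C6 both pseudo-equatorial (C6 is held trans to the CH2Cr carbon by the ring, hence the 7,8-anti relationship) and with bond formation on the butenolide face opposite to the C5 substituent (trans-fused lactone), so that C7 (R) and C8 (S) are set from C6 while the ten-membered ring closes and the exocyclic methylene appears by allylic transposition; the closest known reactions are intermolecular Barbier and Nozaki–Hiyama allylations of aldehydes with 5-substituted 3-(bromomethyl)furan-2(5H)-ones and macrocyclising Nozaki–Hiyama–Kishi allylations of 2-(bromomethyl)acrylates to ten-membered germacranolides.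

**Step 12**
Reactants: 20 (6R,7R,8S)-14-acetoxy-15-[(tert-butyldimethylsilyl)oxy]-8-hydroxygermacra-1(10),4,11(13)-trien-12,6-olide
Product: 21 (6R,7R,8S)-14-acetoxy-15-[(tert-butyldimethylsilyl)oxy]-8-(methacryloyloxy)germacra-1(10),4,11(13)-trien-12,6-olide
Conditions: methacrylic anhydride (3 equiv), Et3N, DMAP (0.2 equiv), CH2Cl2, 0 °C to rt
Reagents that add atoms: methacrylic anhydride, C=C(C)C(=O)OC(=O)C(C)=C
Why: DMAP-catalysed O-acylation of the secondary 8-hydroxyl under a non-nucleophilic base avoids conjugate addition to the α-methylene lactone and changes no stereocentre.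

**Step 13**
Reactants: 21 (6R,7R,8S)-14-acetoxy-15-[(tert-butyldimethylsilyl)oxy]-8-(methacryloyloxy)germacra-1(10),4,11(13)-trien-12,6-olide
Product: 22 (1R,6R,7R,8S,10S)-14-acetoxy-15-[(tert-butyldimethylsilyl)oxy]-1,10-epoxy-8-(methacryloyloxy)germacra-4,11(13)-dien-12,6-olide
Conditions: mCPBA (1.1 equiv), CH2Cl2/aq. pH 8 phosphate buffer, 0 °C
Reagents that add atoms: 3-chloroperoxybenzoic acid, OOC(=O)c1cccc(Cl)c1
Why: Prilezhaev epoxidation is expected at the strained ring-trans C1=C10 alkene (C4=C5 is deactivated by two allylic oxygens and the enoates are inert) from the exposed outer face of the conformer with C14 up, giving the trans-epoxide (1R,10S) stereospecifically.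

**Step 14**
Reactants: 22 (1R,6R,7R,8S,10S)-14-acetoxy-15-[(tert-butyldimethylsilyl)oxy]-1,10-epoxy-8-(methacryloyloxy)germacra-4,11(13)-dien-12,6-olide
Product: 23 (1R,6R,7R,8S,10S)-14-acetoxy-1,10-epoxy-15-hydroxy-8-(methacryloyloxy)germacra-4,11(13)-dien-12,6-olide
Conditions: Et3N·3HF, THF/MeCN, 0 °C to rt
Reagents that add atoms: none
Why: Buffered fluoride desilylation cleaves the primary allylic silyl ether under nearly neutral conditions that spare the epoxide, both esters and the α-methylene lactone.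

**Compound list**
1 | but-2-yne-1,4-diol | OCC#CCO | starting material
2 | 4-[(tert-butyldimethylsilyl)oxy]but-2-yn-1-ol | OCC#CCO[Si](C)(C)C(C)(C)C | intermediate
3 | sodium 3-{[(tert-butyldimethylsilyl)oxy]methyl}-2,2-bis(2-methoxyethoxy)-2,5-dihydro-1,2-oxaluminol-2-uide (cyclic alkenylaluminate) | [Na+].COCCO[Al-]1(OCCOC)OCC=C1CO[Si](C)(C)C(C)(C)C | intermediate (not isolated)
4 | (2Z)-4-[(tert-butyldimethylsilyl)oxy]-3-iodobut-2-en-1-ol | OC/C=C(\I)CO[Si](C)(C)C(C)(C)C | intermediate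
5 | prop-2-yn-1-ol | C#CCO | starting material
6 | (1,3-dioxolan-2-ylmethyl)magnesium bromide | Br[Mg]CC1OCCO1 | starting material
7 | bromoethene | C=CBr | starting material
8 | bromomagnesium (2Z)-3-(bromomagnesio)-2-(1,3-dioxolan-2-ylmethyl)prop-2-en-1-olate (vinylmagnesium chelate) | Br[Mg]OC/C(CC1OCCO1)=C\[Mg]Br | intermediate (not isolated)
9 | (2Z)-2-(1,3-dioxolan-2-ylmethyl)penta-2,4-dien-1-ol | OC/C(CC1OCCO1)=C\C=C | intermediate
10 | (2Z)-2-(1,3-dioxolan-2-ylmethyl)penta-2,4-dien-1-yl acetate | CC(=O)OC/C(CC1OCCO1)=C\C=C | intermediate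
11 | (2Z)-5-(9-borabicyclo[3.3.1]nonan-9-yl)-2-(1,3-dioxolan-2-ylmethyl)pent-2-en-1-yl acetate | CC(=O)OC/C(CC1OCCO1)=C\CCB2C3CCCC2CCC3 | intermediate (not isolated)
12 | (2Z,6E)-6-{[(tert-butyldimethylsilyl)oxy]methyl}-2-(1,3-dioxolan-2-ylmethyl)-8-hydroxyocta-2,6-dien-1-yl acetate | OC/C=C(\CC/C=C(\COC(C)=O)CC1OCCO1)CO[Si](C)(C)C(C)(C)C | intermediate
13 | (2Z,6E)-6-{[(tert-butyldimethylsilyl)oxy]methyl}-2-(1,3-dioxolan-2-ylmethyl)-8-oxoocta-2,6-dien-1-yl acetate | O=C/C=C(\CC/C=C(\COC(C)=O)CC1OCCO1)CO[Si](C)(C)C(C)(C)C | intermediate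
14 | (2Z,6E,8S)-6-{[(tert-butyldimethylsilyl)oxy]methyl}-2-(1,3-dioxolan-2-ylmethyl)-8-hydroxydeca-2,6,9-trien-1-yl acetate | C=C[C@H](O)/C=C(\CC/C=C(\COC(C)=O)CC1OCCO1)CO[Si](C)(C)C(C)(C)C | intermediate
15 | 2-(bromomethyl)prop-2-enoic acid | C=C(CBr)C(=O)O | starting material
16 | (2Z,6E,8S)-8-{[2-(bromomethyl)prop-2-enoyl]oxy}-6-{[(tert-butyldimethylsilyl)oxy]methyl}-2-(1,3-dioxolan-2-ylmethyl)deca-2,6,9-trien-1-yl acetate | C=C[C@H](OC(=O)C(=C)CBr)/C=C(\CC/C=C(\COC(C)=O)CC1OCCO1)CO[Si](C)(C)C(C)(C)C | intermediate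
17 | (2Z,6E)-7-[(2R)-4-(bromomethyl)-5-oxo-2,5-dihydrofuran-2-yl]-6-{[(tert-butyldimethylsilyl)oxy]methyl}-2-(1,3-dioxolan-2-ylmethyl)hepta-2,6-dien-1-yl acetate | BrCC1=C[C@@H](/C=C(\CC/C=C(\COC(C)=O)CC2OCCO2)CO[Si](C)(C)C(C)(C)C)OC1=O | intermediate
18 | (2Z,6E)-7-[(2R)-4-(bromomethyl)-5-oxo-2,5-dihydrofuran-2-yl]-6-{[(tert-butyldimethylsilyl)oxy]methyl}-2-(2-oxoethyl)hepta-2,6-dien-1-yl acetate | BrCC1=C[C@@H](/C=C(\CC/C=C(\COC(C)=O)CC=O)CO[Si](C)(C)C(C)(C)C)OC1=O | intermediate
19 | dichloro{[(5R)-5-substituted 2-oxo-2,5-dihydrofuran-3-yl]methyl}chromium derived from 18 (trivalent chromium, side chain as in 18) | Cl[Cr](Cl)CC1=C[C@@H](/C=C(\CC/C=C(\COC(C)=O)CC=O)CO[Si](C)(C)C(C)(C)C)OC1=O | intermediate (not isolated)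
20 | (6R,7R,8S)-14-acetoxy-15-[(tert-butyldimethylsilyl)oxy]-8-hydroxygermacra-1(10),4,11(13)-trien-12,6-olide (C9 trans to C2 across C1=C10; C3 cis to C6 across C4=C5; H-6 and H-7 trans; H-7 and H-8 trans) | O[C@H]1C/C(COC(C)=O)=C/CC/C(CO[Si](C)(C)C(C)(C)C)=C\[C@H]2OC(=O)C(=C)[C@H]12 | intermediate
21 | (6R,7R,8S)-14-acetoxy-15-[(tert-butyldimethylsilyl)oxy]-8-(methacryloyloxy)germacra-1(10),4,11(13)-trien-12,6-olide | C=C(C)C(=O)O[C@H]1C/C(COC(C)=O)=C/CC/C(CO[Si](C)(C)C(C)(C)C)=C\[C@H]2OC(=O)C(=C)[C@H]12 | intermediate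
22 | (1R,6R,7R,8S,10S)-14-acetoxy-15-[(tert-butyldimethylsilyl)oxy]-1,10-epoxy-8-(methacryloyloxy)germacra-4,11(13)-dien-12,6-olide | C=C(C)C(=O)O[C@H]1C[C@@]2(COC(C)=O)O[C@@H]2CC/C(CO[Si](C)(C)C(C)(C)C)=C\[C@H]2OC(=O)C(=C)[C@H]12 | intermediate
23 | (1R,6R,7R,8S,10S)-14-acetoxy-1,10-epoxy-15-hydroxy-8-(methacryloyloxy)germacra-4,11(13)-dien-12,6-olide (CNP0306006.2) | C=C(C)C(=O)O[C@H]1C[C@@]2(COC(C)=O)O[C@@H]2CC/C(CO)=C\[C@H]2OC(=O)C(=C)[C@H]12 | target

**Step count**
Total: 14 steps. Longest linear sequence: 12 steps (steps 1, 2, 5–14; the branch through steps 3 and 4 is equally long).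

**Three steps most likely to fail, with fallbacks**

Step 11 (macrocyclising allylation). The cyclisation may oligomerise, give the cis-fused or 8-epi product, or translactonise. The fallback replaces the reductively generated allylchromium by an isolable allylboron nucleophile. Setting out from 17, zerovalent-palladium-catalysed borylation of the allylic bromide (bis(pinacolato)diboron, Pd2(dba)3, AsPh3, toluene, rt; the allylic acetate is inert in toluene) gives (2Z,6E)-6-{[(tert-butyldimethylsilyl)oxy]methyl}-2-(1,3-dioxolan-2-ylmethyl)-7-{(2R)-5-oxo-4-[(4,4,5,5-tetramethyl-1,3,2-dioxaborolan-2-yl)methyl]-2,5-dihydrofuran-2-yl}hepta-2,6-dien-1-yl acetate F1. Acetal hydrolysis as in step 10 gives the corresponding 2-(2-oxoethyl) aldehyde F2. Sc(OTf)3-catalysed intramolecular allylboration at 2 mM (closed chair transition state, same trans/anti outcome) and aqueous work-up bring the route back at 20.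

Step 3 (carbomagnesiation with the acetal Grignard 6). This β-alkoxy Grignard may be too unreactive or may eliminate. The fallback brings in C9–C8 as an allyl group and makes the aldehyde carbon by oxidative cleavage. Setting out from 5, anti-allylmagnesiation with allylmagnesium bromide (CH2=CHCH2MgBr) and an iodine quench give (2Z)-3-iodo-2-(prop-2-en-1-yl)prop-2-en-1-ol F3. Acetylation gives (2Z)-3-iodo-2-(prop-2-en-1-yl)prop-2-en-1-yl acetate F4. Lemieux–Johnson cleavage (OsO4 cat., NaIO4, 2,6-lutidine) of the only electron-rich alkene gives (2Z)-3-iodo-2-(2-oxoethyl)prop-2-en-1-yl acetate F5. Noyori acetalisation (1,2-bis(trimethylsilyloxy)ethane, TMSOTf cat., −78 °C) gives (2Z)-2-(1,3-dioxolan-2-ylmethyl)-3-iodoprop-2-en-1-yl acetate F6. Stille coupling with tributyl(vinyl)stannane (Pd2(dba)3, AsPh3) brings the route back at 10.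

Step 13 (epoxidation). mCPBA may attack C4=C5 or the wrong face of C1=C10. The fallback makes the epoxidation hydroxyl-directed and reagent-controlled. Setting out from 21, lipase hydrolysis of the primary allylic acetate (Candida antarctica lipase B, pH 7 buffer/acetone) gives (6R,7R,8S)-15-[(tert-butyldimethylsilyl)oxy]-14-hydroxy-8-(methacryloyloxy)germacra-1(10),4,11(13)-trien-12,6-olide F7. Sharpless asymmetric epoxidation (Ti(OiPr)4, L-(+)-diethyl tartrate, tert-butyl hydroperoxide, −20 °C), which can only engage the C14 allylic alcohol, gives (1R,6R,7R,8S,10S)-15-[(tert-butyldimethylsilyl)oxy]-1,10-epoxy-14-hydroxy-8-(methacryloyloxy)germacra-4,11(13)-dien-12,6-olide F8. Acetylation (Ac2O, pyridine) brings the route back at 22.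

**Further compounds**
F1 | step 11 | (2Z,6E)-6-{[(tert-butyldimethylsilyl)oxy]methyl}-2-(1,3-dioxolan-2-ylmethyl)-7-{(2R)-5-oxo-4-[(4,4,5,5-tetramethyl-1,3,2-dioxaborolan-2-yl)methyl]-2,5-dihydrofuran-2-yl}hepta-2,6-dien-1-yl acetate | CC1(C)OB(CC2=C[C@@H](/C=C(\CC/C=C(\COC(C)=O)CC3OCCO3)CO[Si](C)(C)C(C)(C)C)OC2=O)OC1(C)C
F2 | step 11 | (2Z,6E)-6-{[(tert-butyldimethylsilyl)oxy]methyl}-2-(2-oxoethyl)-7-{(2R)-5-oxo-4-[(4,4,5,5-tetramethyl-1,3,2-dioxaborolan-2-yl)methyl]-2,5-dihydrofuran-2-yl}hepta-2,6-dien-1-yl acetate | CC1(C)OB(CC2=C[C@@H](/C=C(\CC/C=C(\COC(C)=O)CC=O)CO[Si](C)(C)C(C)(C)C)OC2=O)OC1(C)C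
F3 | step 3 | (2Z)-3-iodo-2-(prop-2-en-1-yl)prop-2-en-1-ol | OC/C(CC=C)=C\I
F4 | step 3 | (2Z)-3-iodo-2-(prop-2-en-1-yl)prop-2-en-1-yl acetate | CC(=O)OC/C(CC=C)=C\I
F5 | step 3 | (2Z)-3-iodo-2-(2-oxoethyl)prop-2-en-1-yl acetate | CC(=O)OC/C(CC=O)=C\I
F6 | step 3 | (2Z)-2-(1,3-dioxolan-2-ylmethyl)-3-iodoprop-2-en-1-yl acetate | CC(=O)OC/C(CC1OCCO1)=C\I
F7 | step 13 | (6R,7R,8S)-15-[(tert-butyldimethylsilyl)oxy]-14-hydroxy-8-(methacryloyloxy)germacra-1(10),4,11(13)-trien-12,6-olide | C=C(C)C(=O)O[C@H]1C/C(CO)=C/CC/C(CO[Si](C)(C)C(C)(C)C)=C\[C@H]2OC(=O)C(=C)[C@H]12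
F8 | step 13 | (1R,6R,7R,8S,10S)-15-[(tert-butyldimethylsilyl)oxy]-1,10-epoxy-14-hydroxy-8-(methacryloyloxy)germacra-4,11(13)-dien-12,6-olide | C=C(C)C(=O)O[C@H]1C[C@@]2(CO)O[C@@H]2CC/C(CO[Si](C)(C)C(C)(C)C)=C\[C@H]2OC(=O)C(=C)[C@H]12
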